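**Retrosynthetic overview**

1. Feature: the 7-hydroxy-2,3-dihydrobenzofuran (O1, C2 with the 4-hydroxyphenyl group, C3 with the 3,5-dihydroxyphenyl group, benzo ring joined to the rest at C5). Its O1–C2 unit is read as the OCH2 of a 4-methoxybenzyl ether on a guaiacol-type oxygen and its C3 as a diaryl carbene carbon, so C2–C3 is the bond to make.
2. Tetrahydrofuran: ten O-methyl groups off last; both ring C–O bonds from a 1,4-diol; the two anisyl carbinol carbons from two aryl Grignard additions; C3'–C4' by Ireland–Claisen rearrangement of a (Z)-allylic arylacetate (chirality from (S)-but-3-yn-2-ol); aryl–C3' by Sonogashira coupling at the triflate of the C4 oxygen.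
3. 4,6-Dioxygenated dihydrobenzofuran: C2–aryl by decarboxylative arylation; O1–C2 by ring contraction of a 3-bromo-dihydrocoumarin (the lactone carbonyl leaves as CO2); C3–aryl by Rh-catalysed asymmetric 1,4-addition of an arylboronic acid to 5-(benzyloxy)-7-methoxycoumarin.
4. The boronic acid comes from the 5-bromo-7-methoxy-dihydrobenzofuran, closed by enantioselective Rh-carbene C–H insertion of a diaryldiazomethane into its own 4-methoxybenzyl ether.
5. Ring order: 7-oxygenated dihydrofuran ring (step 5), 4,6-dioxygenated dihydrofuran ring (step 11), tetrahydrofuran ring (step 23).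

Key step: step 5

Remark: the sense of induction of Rh2(R-PTAD)4 (step 5) and of (S)-SEGPHOS (step 9) is assigned by analogy with simpler substrates; the antipodal catalyst is to be used if the first run shows the opposite sense.

Names used below: A = (2R,3R)-3-(3,5-dimethoxyphenyl)-7-methoxy-2-(4-methoxyphenyl)-2,3-dihydro-1-benzofuran-5-yl. B = (2S,3S)-6-methoxy-2-(4-methoxyphenyl)-3-A-2,3-dihydro-1-benzofuran-4-yl. C2'–C5' are the tetrahydrofuran carbons (C2' and C5' carry 4-methoxyphenyl, C3' carries B, C4' carries 3,5-dimethoxyphenyl).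

**Route**

Step 1
Reactants: 1 5-bromo-2-hydroxy-3-methoxybenzaldehyde; 2 4-methoxybenzyl chloride
Product: 3 5-bromo-3-methoxy-2-[(4-methoxyphenyl)methoxy]benzaldehyde
Conditions: K2CO3, KI (cat.), DMF, 60 °C
Reagents that add atoms: none
Why: Williamson ether synthesis: the phenoxide (acidified by the ortho formyl group) displaces the benzylic chloride and installs the OCH2 carbon that becomes C2.

Step 2
Reactants: 3 5-bromo-3-methoxy-2-[(4-methoxyphenyl)methoxy]benzaldehyde; 4 1-bromo-3,5-dimethoxybenzene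
Product: 6 [5-bromo-3-methoxy-2-[(4-methoxyphenyl)methoxy]phenyl](3,5-dimethoxyphenyl)methanol (racemic), via aryl Grignard reagent 5 (not isolated)
Conditions: 4, Mg, I2 (cat.), THF, 50 °C; then 3, THF, −20 °C to 0 °C; aq. NH4Cl
Reagents that add atoms: none
Why: Grignard addition to an aldehyde: the preformed arylmagnesium bromide adds to the formyl group much faster than it exchanges with the aryl bromide of 3, and the racemic carbinol centre is removed in step 3.

Step 3
Reactants: 6 the diaryl carbinol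
Product: 7 [5-bromo-3-methoxy-2-[(4-methoxyphenyl)methoxy]phenyl](3,5-dimethoxyphenyl)methanone
Conditions: activated MnO2 (10 equiv), CH2Cl2, rt
Reagents that add atoms: none
Why: MnO2 oxidation of a doubly benzylic alcohol gives the benzophenone and leaves the benzyl ether and the aryl bromide alone.

Step 4
Reactants: 7 the diaryl ketone
Product: 8 hydrazone of 7 (E/Z mixture)
Conditions: N2H4·H2O (10 equiv), AcOH (cat.), EtOH, 80 °C
Reagents that add atoms: hydrazine NN
Why: Acid-catalysed hydrazone condensation of a diaryl ketone, with excess hydrazine to suppress azine formation; both geometric isomers lead to the same diazo compound.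

Step 5
Reactants: 8 hydrazone of 7
Product: 11 (2R,3R)-5-bromo-3-(3,5-dimethoxyphenyl)-7-methoxy-2-(4-methoxyphenyl)-2,3-dihydro-1-benzofuran (trans), via diazo compound 9 (not isolated), via cis-dihydrobenzofuran 10 (not isolated)
Conditions: MnO2 (8 equiv), CH2Cl2, 0 °C, filter through Celite; filtrate added to Rh2(R-PTAD)4 (1 mol %), CH2Cl2, 0 °C to rt; then TFA (5 vol %), 0 °C
Reagents that add atoms: none
Why: MnO2 dehydrogenates the hydrazone to the diaryldiazomethane 9, from which the dirhodium carboxylate expels N2 to give a donor/donor rhodium carbene. The carbene inserts into a benzylic C–H bond of the neighbouring OCH2Ar group through a three-centre, hydride-transfer-like transition state and so forms C2–C3; the closest known reaction type is the enantioselective dirhodium-catalysed intramolecular C–H insertion of diaryl carbenes into benzyl ethers to give 2,3-diaryl-2,3-dihydrobenzofurans. The dihydrofuran ring closes by a formal 1,5-insertion, the C–H bond five atoms from the carbene carbon being the only one that gives a five-membered ring. C3 (R) is set by the chiral carboxylate ligands, which differentiate the faces of the carbene. C2 is expected to form cis to the C3 aryl group (10) and is then inverted by TFA through reversible ionisation of the C2–O bond (p-anisyl-stabilised cation, re-closure by the phenol) to the more stable trans isomer, C3 not being touched. The step needs chemoselectivity for this C–H bond over the four methoxy groups, the aryl bromide and carbene dimerisation, which the low electrophilicity of a donor/donor carbene and the double activation of the C–H bond (α to oxygen and to the anisyl ring) should secure.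

Step 6
Reactants: 11 the trans 5-bromo-dihydrobenzofuran
Product: 12 A-B(OH)2, [(2R,3R)-3-(3,5-dimethoxyphenyl)-7-methoxy-2-(4-methoxyphenyl)-2,3-dihydro-1-benzofuran-5-yl]boronic acid
Conditions: B2(OH)4 (3 equiv), XPhos Pd G2 (2 mol %), XPhos (4 mol %), KOAc (3 equiv), EtOH, 80 °C
Reagents that add atoms: tetrahydroxydiboron OB(O)B(O)O
Why: Miyaura-type Pd-catalysed borylation of an aryl bromide gives the boronic acid directly under weakly basic conditions that cannot open the benzylic ring ether or deprotonate C3.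

Step 7
Reactants: 13 5,7-dihydroxycoumarin
Product: 14 5-hydroxy-7-methoxycoumarin
Conditions: MeI (1.05 equiv), K2CO3 (1.0 equiv), acetone, rt
Reagents that add atoms: iodomethane CI
Why: Williamson methylation under substrate control: the 7-OH, para-conjugated to the lactone enoate and unhindered, is the more acidic and accessible phenol and should be alkylated before the peri 5-OH (any 5-O-methyl isomer is removed by chromatography).

Step 8
Reactants: 14 5-hydroxy-7-methoxycoumarin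
Product: 15 5-(benzyloxy)-7-methoxycoumarin
Conditions: BnBr, K2CO3, DMF, 50 °C
Reagents that add atoms: benzyl bromide BrCc1ccccc1
Why: Williamson benzylation of the remaining phenol gives an ether that survives steps 9–12 and is later removed by hydrogenolysis without loss of the methyl ethers.

Step 9
Reactants: 12 A-B(OH)2; 15 5-(benzyloxy)-7-methoxycoumarin
Product: 16 (4S)-4-A-5-(benzyloxy)-7-methoxychroman-2-one
Conditions: [Rh(acac)(C2H4)2] (5 mol %), (S)-SEGPHOS (5.5 mol %), 15 (3 equiv), dioxane/H2O 10:1, 60 °C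
Reagents that add atoms: none
Why: Hayashi–Miyaura Rh-catalysed asymmetric 1,4-addition to a coumarin: the aryl–Rh(I) species adds across C3=C4 and the oxa-π-allyl rhodium is protonated by water, the new C4 centre (S) being set by the bisphosphine and not by the remote centres of 12; the coumarin is used in excess so that protodeboronation of 12 is not limiting.

Step 10
Reactants: 16 the 4-aryl-dihydrocoumarin
Product: 18 (3R,4S)-4-A-5-(benzyloxy)-3-bromo-7-methoxychroman-2-one, via lithium enolate 17 (not isolated)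
Conditions: LiHMDS (1.1 equiv), THF, −78 °C; then NBS (1.1 equiv), −78 °C; aq. NH4Cl
Reagents that add atoms: N-bromosuccinimide O=C1CCC(=O)N1Br
Why: α-Bromination of a lactone enolate: NBS should approach C3 anti to the C4 aryl group (3,4-trans), and C4, being β to the carbonyl, cannot enolise and keeps its configuration.

Step 11
Reactants: 18 the 3-bromo-dihydrocoumarin
Product: 20 (2S,3S)-3-A-4-(benzyloxy)-6-methoxy-2,3-dihydro-1-benzofuran-2-carboxylic acid, via ring-opened bromo acid 19 (not isolated)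
Conditions: LiOH (4 equiv), THF/H2O 3:1, 0 °C to rt; then 1 M HCl
Reagents that add atoms: lithium hydroxide [Li+].[OH-]
Why: Perkin-type ring contraction of a 3-halo-dihydrocoumarin: hydroxide opens the aryl ester and the freed phenoxide displaces the α-bromide by intramolecular Williamson 5-exo-tet closure with inversion, giving the 2,3-trans acid; the C2 configuration is erased in step 12 and C3 is untouched.

Step 12
Reactants: 20 the dihydrobenzofuran-2-carboxylic acid; 21 4-iodoanisole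
Product: 22 (2S,3S)-3-A-4-(benzyloxy)-6-methoxy-2-(4-methoxyphenyl)-2,3-dihydro-1-benzofuran
Conditions: Ir[dF(CF3)ppy]2(dtbbpy)PF6 (2 mol %), NiCl2·glyme (10 mol %), dtbbpy (15 mol %), 21 (3 equiv), Cs2CO3 (1.5 equiv), DMF, blue LEDs, rt
Reagents that add atoms: none
Why: Metallaphotoredox decarboxylative arylation of an α-oxy carboxylic acid: the carboxylate is oxidised by the excited iridium complex, loses CO2, and the α-aryloxy radical is captured by the aryl–nickel species anti to the C3 aryl group, giving C2 (S) trans to C3; any cis epimer would converge to trans later, since C2 is now a p-anisyl ether carbon that equilibrates under acid.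

Step 13
Reactants: 22 the 4-benzyloxy-dihydrobenzofuran
Product: 23 B-OH, (2S,3S)-3-A-6-methoxy-2-(4-methoxyphenyl)-2,3-dihydro-1-benzofuran-4-ol
Conditions: H2 (1 atm), 10% Pd/C, EtOAc/MeOH, rt, stopped after one equivalent of H2
Reagents that add atoms: none
Why: Hydrogenolysis of an aryl benzyl ether, which is much faster than cleavage of the benzylic C2–O bonds of the two dihydrofuran rings.

Step 14
Reactants: 23 B-OH
Product: 24 B-OTf, the trifluoromethanesulfonate of 23
Conditions: Tf2O, pyridine, CH2Cl2, −10 °C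
Reagents that add atoms: triflic anhydride O=S(=O)(OS(=O)(=O)C(F)(F)F)C(F)(F)F
Why: O-Sulfonylation of the phenol turns the C4 oxygen into a leaving group for cross-coupling.

Step 15
Reactants: 24 B-OTf; 25 (S)-but-3-yn-2-ol
Product: 26 (2S)-4-B-but-3-yn-2-ol
Conditions: PdCl2(PPh3)2 (5 mol %), CuI (10 mol %), Et3N, DMF, 70 °C
Reagents that add atoms: none
Why: Sonogashira coupling of an aryl triflate with a terminal alkyne, the slim linear alkyne being the least demanding partner for the hindered C4 position; the carbinol centre is not involved.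

Step 16
Reactants: 26 the propargylic alcohol
Product: 27 (2S,3Z)-4-B-but-3-en-2-ol
Conditions: H2 (1 atm), Lindlar catalyst, quinoline, EtOAc, rt
Reagents that add atoms: none
Why: Lindlar semi-hydrogenation adds H2 syn to the alkyne and gives the Z-alkene that step 18 needs, the poisoned catalyst leaving the benzylic ring ethers intact.

Step 17
Reactants: 27 the (Z)-allylic alcohol; 28 (3,5-dimethoxyphenyl)acetic acid
Product: 29 (2S,3Z)-4-B-but-3-en-2-yl (3,5-dimethoxyphenyl)acetate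
Conditions: EDC·HCl, DMAP (cat.), CH2Cl2, 0 °C to rt
Reagents that add atoms: none
Why: Steglich esterification acylates the oxygen at neutral pH, so the allylic carbinol carbon keeps its S configuration.

Step 18
Reactants: 29 the (Z)-allylic arylacetate
Product: 32 (2R,3S,4E)-3-B-2-(3,5-dimethoxyphenyl)hex-4-enoic acid, via silyl ketene acetal 30 (not isolated), via trimethylsilyl ester 31 (not isolated)
Conditions: LiHMDS (1.3 equiv), TMSCl (2 equiv), THF/DMPU 4:1, −78 °C to rt; then 1 M HCl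
Reagents that add atoms: none
Why: Ireland–Claisen rearrangement: the arylacetate is expected to enolise with the aryl group cis to O–Li, giving the (Z)-ketene acetal, which rearranges through a chair with the methyl and 3,5-dimethoxyphenyl groups equatorial and B axial (Z-alkene), so that the S carbinol centre is relayed into C3' (S) and C4' (R) in the erythro relationship that becomes 3,4-cis in the tetrahydrofuran.

Step 19
Reactants: 32 the hexenoic acid
Product: 34 (3R,4S)-4-B-3-(3,5-dimethoxyphenyl)-5-hydroxydihydrofuran-2(3H)-one (anomer mixture), via vicinal diol 33 (not isolated)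
Conditions: OsO4 (2 mol %), NaIO4 (4 equiv), 2,6-lutidine (2 equiv), dioxane/H2O 3:1, rt
Reagents that add atoms: osmium tetroxide O=[Os](=O)(=O)=O (oxygen carrier, replenished by sodium periodate [Na+].[O-]I(=O)(=O)=O)
Why: Lemieux–Johnson oxidation cleaves the only alkene (run on the lutidinium carboxylate so that the diol is cleaved before it can lactonise), and the γ-oxo acid closes to its cyclic pseudo-acid, which masks the epimerisable α-aryl aldehyde.

Step 20
Reactants: 34 the hydroxy lactone; 35 4-methoxyphenylmagnesium bromide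
Product: 37 (3R,4S)-4-B-3-(3,5-dimethoxyphenyl)-5-(4-methoxyphenyl)dihydrofuran-2(3H)-one (C5 epimers), via hydroxy acid 36 (not isolated)
Conditions: 35 (3.5 equiv), THF, −78 °C to 0 °C; then 1 M HCl, TsOH (cat.), CH2Cl2, rt
Reagents that add atoms: none
Why: Grignard addition to the open aldehyde form of the pseudo-acid (the first equivalent deprotonates and opens the lactol, the magnesium carboxylate is inert), then acid-promoted lactonisation; C2' forms as a mixture that is settled in step 23.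

Step 21
Reactants: 37 the γ-lactone
Product: 38 (3R,4S)-4-B-3-(3,5-dimethoxyphenyl)-5-(4-methoxyphenyl)tetrahydrofuran-2-ol (C2 and C5 epimers)
Conditions: DIBAL-H (1.2 equiv), CH2Cl2, −78 °C; Rochelle salt
Reagents that add atoms: none
Why: DIBAL-H half-reduction of a γ-lactone stops at the lactol at −78 °C (stable aluminium hemiacetal) and does not enolise the α-aryl centre C4'.

Step 22
Reactants: 38 the lactol; 35 4-methoxyphenylmagnesium bromide
Product: 39 (2S,3R)-2-B-3-(3,5-dimethoxyphenyl)-1,4-bis(4-methoxyphenyl)butane-1,4-diol (C1 and C4 epimers)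
Conditions: 35 (4 equiv), THF, −78 °C to 0 °C; aq. NH4Cl
Reagents that add atoms: none
Why: Grignard addition to the hydroxy aldehyde tautomer of a lactol gives the 1,4-diol, the low temperature keeping the α-aryl aldehyde from enolising; the C5' carbinol centre again forms as a mixture.

Step 23
Reactants: 39 the 1,4-diol
Product: 40 (2R,3S,4R,5S)-3-B-4-(3,5-dimethoxyphenyl)-2,5-bis(4-methoxyphenyl)tetrahydrofuran
Conditions: BF3·OEt2 (0.5 equiv), CH2Cl2, −40 °C to 0 °C; aq. NaHCO3
Reagents that add atoms: none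
Why: Acid-mediated SN1 cyclodehydration of a 1,4-diaryl-butane-1,4-diol: either p-anisyl carbinol ionises and is trapped by the other hydroxyl (5-exo), and because both ring C–O bonds re-ionise under the same conditions, C2' and C5' should converge on the isomer with each anisyl group trans to its neighbour, while C3' and C4' cannot ionise and keep their configuration.

Step 24
Reactants: 40 decamethyl ether of the target
Product: 41 target
Conditions: BBr3 (30 equiv), CH2Cl2, −78 °C to 0 °C; MeOH then H2O at −78 °C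
Reagents that add atoms: none
Why: Lewis-acid ether cleavage: BBr3 removes all ten aryl methyl groups (bromide attacks the methyl of each aryloxyborane), the three secondary benzylic ring ethers being expected to survive at low temperature with a cold quench.

**Compound list**

1 | 5-bromo-2-hydroxy-3-methoxybenzaldehyde | COc1cc(Br)cc(C=O)c1O | starting material
2 | 4-methoxybenzyl chloride | COc1ccc(CCl)cc1 | starting material
3 | 5-bromo-3-methoxy-2-[(4-methoxyphenyl)methoxy]benzaldehyde | COc1ccc(COc2c(C=O)cc(Br)cc2OC)cc1 | intermediate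
4 | 1-bromo-3,5-dimethoxybenzene | COc1cc(Br)cc(OC)c1 | starting material
5 | 3,5-dimethoxyphenylmagnesium bromide (not isolated) | COc1cc([Mg]Br)cc(OC)c1 | intermediate
6 | [5-bromo-3-methoxy-2-[(4-methoxyphenyl)methoxy]phenyl](3,5-dimethoxyphenyl)methanol (racemic) | COc1ccc(COc2c(C(O)c3cc(OC)cc(OC)c3)cc(Br)cc2OC)cc1 | intermediate
7 | [5-bromo-3-methoxy-2-[(4-methoxyphenyl)methoxy]phenyl](3,5-dimethoxyphenyl)methanone | COc1ccc(COc2c(C(=O)c3cc(OC)cc(OC)c3)cc(Br)cc2OC)cc1 | intermediate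
8 | hydrazone of 7 (E/Z mixture) | COc1ccc(COc2c(C(=NN)c3cc(OC)cc(OC)c3)cc(Br)cc2OC)cc1 | intermediate
9 | [5-bromo-3-methoxy-2-[(4-methoxyphenyl)methoxy]phenyl](3,5-dimethoxyphenyl)diazomethane (not isolated) | [N-]=[N+]=C(c1cc(OC)cc(OC)c1)c1cc(Br)cc(OC)c1OCc1ccc(OC)cc1 | intermediate
10 | (2S,3R)-5-bromo-3-(3,5-dimethoxyphenyl)-7-methoxy-2-(4-methoxyphenyl)-2,3-dihydro-1-benzofuran, cis (not isolated) | Brc1cc(OC)c2c(c1)[C@@H](c1cc(OC)cc(OC)c1)[C@@H](c1ccc(OC)cc1)O2 | intermediate
11 | (2R,3R)-5-bromo-3-(3,5-dimethoxyphenyl)-7-methoxy-2-(4-methoxyphenyl)-2,3-dihydro-1-benzofuran, trans | Brc1cc(OC)c2c(c1)[C@@H](c1cc(OC)cc(OC)c1)[C@H](c1ccc(OC)cc1)O2 | intermediate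
12 | A-B(OH)2, [(2R,3R)-3-(3,5-dimethoxyphenyl)-7-methoxy-2-(4-methoxyphenyl)-2,3-dihydro-1-benzofuran-5-yl]boronic acid | OB(O)c1cc(OC)c2c(c1)[C@@H](c1cc(OC)cc(OC)c1)[C@H](c1ccc(OC)cc1)O2 | intermediate
13 | 5,7-dihydroxycoumarin | O=c1ccc2c(O)cc(O)cc2o1 | starting material
14 | 5-hydroxy-7-methoxycoumarin | O=c1ccc2c(O)cc(OC)cc2o1 | intermediate
15 | 5-(benzyloxy)-7-methoxycoumarin | O=c1ccc2c(OCc3ccccc3)cc(OC)cc2o1 | intermediate
16 | (4S)-4-A-5-(benzyloxy)-7-methoxychroman-2-one | O=C1C[C@@H](c2cc(OC)c3c(c2)[C@@H](c2cc(OC)cc(OC)c2)[C@H](c2ccc(OC)cc2)O3)c2c(OCc3ccccc3)cc(OC)cc2O1 | intermediate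
17 | lithium enolate of 16 (not isolated) | [Li]OC1=C[C@@H](c2cc(OC)c3c(c2)[C@@H](c2cc(OC)cc(OC)c2)[C@H](c2ccc(OC)cc2)O3)c2c(OCc3ccccc3)cc(OC)cc2O1 | intermediate
18 | (3R,4S)-4-A-5-(benzyloxy)-3-bromo-7-methoxychroman-2-one | O=C1[C@H](Br)[C@@H](c2cc(OC)c3c(c2)[C@@H](c2cc(OC)cc(OC)c2)[C@H](c2ccc(OC)cc2)O3)c2c(OCc3ccccc3)cc(OC)cc2O1 | intermediate
19 | (2R,3S)-3-A-3-[2-(benzyloxy)-6-hydroxy-4-methoxyphenyl]-2-bromopropanoic acid, present as its dianion (not isolated) | OC(=O)[C@H](Br)[C@@H](c1cc(OC)c2c(c1)[C@@H](c1cc(OC)cc(OC)c1)[C@H](c1ccc(OC)cc1)O2)c1c(OCc2ccccc2)cc(OC)cc1O | intermediate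
20 | (2S,3S)-3-A-4-(benzyloxy)-6-methoxy-2,3-dihydro-1-benzofuran-2-carboxylic acid | OC(=O)[C@H]1Oc2cc(OC)cc(OCc3ccccc3)c2[C@@H]1c1cc(OC)c2c(c1)[C@@H](c1cc(OC)cc(OC)c1)[C@H](c1ccc(OC)cc1)O2 | intermediate
21 | 4-iodoanisole | COc1ccc(I)cc1 | starting material
22 | (2S,3S)-3-A-4-(benzyloxy)-6-methoxy-2-(4-methoxyphenyl)-2,3-dihydro-1-benzofuran | COc1ccc([C@H]2Oc3cc(OC)cc(OCc4ccccc4)c3[C@@H]2c2cc(OC)c3c(c2)[C@@H](c2cc(OC)cc(OC)c2)[C@H](c2ccc(OC)cc2)O3)cc1 | intermediate
23 | B-OH, (2S,3S)-3-A-6-methoxy-2-(4-methoxyphenyl)-2,3-dihydro-1-benzofuran-4-ol | COc1ccc([C@H]2Oc3cc(OC)cc(O)c3[C@@H]2c2cc(OC)c3c(c2)[C@@H](c2cc(OC)cc(OC)c2)[C@H](c2ccc(OC)cc2)O3)cc1 | intermediate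
24 | B-OTf, trifluoromethanesulfonate of 23 | COc1ccc([C@H]2Oc3cc(OC)cc(OS(=O)(=O)C(F)(F)F)c3[C@@H]2c2cc(OC)c3c(c2)[C@@H](c2cc(OC)cc(OC)c2)[C@H](c2ccc(OC)cc2)O3)cc1 | intermediate
25 | (S)-but-3-yn-2-ol | C#C[C@H](C)O | starting material
26 | (2S)-4-B-but-3-yn-2-ol | COc1ccc([C@H]2Oc3cc(OC)cc(C#C[C@H](C)O)c3[C@@H]2c2cc(OC)c3c(c2)[C@@H](c2cc(OC)cc(OC)c2)[C@H](c2ccc(OC)cc2)O3)cc1 | intermediate
27 | (2S,3Z)-4-B-but-3-en-2-ol | COc1ccc([C@H]2Oc3cc(OC)cc(/C=C\[C@H](C)O)c3[C@@H]2c2cc(OC)c3c(c2)[C@@H](c2cc(OC)cc(OC)c2)[C@H](c2ccc(OC)cc2)O3)cc1 | intermediate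
28 | (3,5-dimethoxyphenyl)acetic acid | COc1cc(CC(=O)O)cc(OC)c1 | starting material
29 | (2S,3Z)-4-B-but-3-en-2-yl (3,5-dimethoxyphenyl)acetate | COc1ccc([C@H]2Oc3cc(OC)cc(/C=C\[C@H](C)OC(=O)Cc4cc(OC)cc(OC)c4)c3[C@@H]2c2cc(OC)c3c(c2)[C@@H](c2cc(OC)cc(OC)c2)[C@H](c2ccc(OC)cc2)O3)cc1 | intermediate
30 | (Z)-O-trimethylsilyl ketene acetal of 29 (not isolated) | COc1ccc([C@H]2Oc3cc(OC)cc(/C=C\[C@H](C)O/C(O[Si](C)(C)C)=C/c4cc(OC)cc(OC)c4)c3[C@@H]2c2cc(OC)c3c(c2)[C@@H](c2cc(OC)cc(OC)c2)[C@H](c2ccc(OC)cc2)O3)cc1 | intermediate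
31 | trimethylsilyl ester of 32 (not isolated) | COc1ccc([C@H]2Oc3cc(OC)cc([C@@H](/C=C/C)[C@H](c4cc(OC)cc(OC)c4)C(=O)O[Si](C)(C)C)c3[C@@H]2c2cc(OC)c3c(c2)[C@@H](c2cc(OC)cc(OC)c2)[C@H](c2ccc(OC)cc2)O3)cc1 | intermediate
32 | (2R,3S,4E)-3-B-2-(3,5-dimethoxyphenyl)hex-4-enoic acid | COc1ccc([C@H]2Oc3cc(OC)cc([C@@H](/C=C/C)[C@H](c4cc(OC)cc(OC)c4)C(=O)O)c3[C@@H]2c2cc(OC)c3c(c2)[C@@H](c2cc(OC)cc(OC)c2)[C@H](c2ccc(OC)cc2)O3)cc1 | intermediate
33 | (2R,3S)-3-B-2-(3,5-dimethoxyphenyl)-4,5-dihydroxyhexanoic acid, diol epimers (not isolated) | COc1ccc([C@H]2Oc3cc(OC)cc([C@@H](C(O)C(C)O)[C@H](c4cc(OC)cc(OC)c4)C(=O)O)c3[C@@H]2c2cc(OC)c3c(c2)[C@@H](c2cc(OC)cc(OC)c2)[C@H](c2ccc(OC)cc2)O3)cc1 | intermediate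
34 | (3R,4S)-4-B-3-(3,5-dimethoxyphenyl)-5-hydroxydihydrofuran-2(3H)-one, anomer mixture | COc1ccc([C@H]2Oc3cc(OC)cc([C@H]4C(O)OC(=O)[C@H]4c4cc(OC)cc(OC)c4)c3[C@@H]2c2cc(OC)c3c(c2)[C@@H](c2cc(OC)cc(OC)c2)[C@H](c2ccc(OC)cc2)O3)cc1 | intermediate
35 | 4-methoxyphenylmagnesium bromide (THF solution) | COc1ccc([Mg]Br)cc1 | starting material
36 | (2R,3S)-3-B-2-(3,5-dimethoxyphenyl)-4-hydroxy-4-(4-methoxyphenyl)butanoic acid, C4 epimers (not isolated) | COc1ccc([C@H]2Oc3cc(OC)cc([C@@H](C(O)c4ccc(OC)cc4)[C@H](c4cc(OC)cc(OC)c4)C(=O)O)c3[C@@H]2c2cc(OC)c3c(c2)[C@@H](c2cc(OC)cc(OC)c2)[C@H](c2ccc(OC)cc2)O3)cc1 | intermediate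
37 | (3R,4S)-4-B-3-(3,5-dimethoxyphenyl)-5-(4-methoxyphenyl)dihydrofuran-2(3H)-one, C5 epimers | COc1ccc([C@H]2Oc3cc(OC)cc([C@H]4C(c5ccc(OC)cc5)OC(=O)[C@H]4c4cc(OC)cc(OC)c4)c3[C@@H]2c2cc(OC)c3c(c2)[C@@H](c2cc(OC)cc(OC)c2)[C@H](c2ccc(OC)cc2)O3)cc1 | intermediate
38 | (3R,4S)-4-B-3-(3,5-dimethoxyphenyl)-5-(4-methoxyphenyl)tetrahydrofuran-2-ol, C2 and C5 epimers | COc1ccc([C@H]2Oc3cc(OC)cc([C@H]4C(c5ccc(OC)cc5)OC(O)[C@H]4c4cc(OC)cc(OC)c4)c3[C@@H]2c2cc(OC)c3c(c2)[C@@H](c2cc(OC)cc(OC)c2)[C@H](c2ccc(OC)cc2)O3)cc1 | intermediate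
39 | (2S,3R)-2-B-3-(3,5-dimethoxyphenyl)-1,4-bis(4-methoxyphenyl)butane-1,4-diol, C1 and C4 epimers | COc1ccc([C@H]2Oc3cc(OC)cc([C@@H](C(O)c4ccc(OC)cc4)[C@H](c4cc(OC)cc(OC)c4)C(O)c4ccc(OC)cc4)c3[C@@H]2c2cc(OC)c3c(c2)[C@@H](c2cc(OC)cc(OC)c2)[C@H](c2ccc(OC)cc2)O3)cc1 | intermediate
40 | (2R,3S,4R,5S)-3-B-4-(3,5-dimethoxyphenyl)-2,5-bis(4-methoxyphenyl)tetrahydrofuran | COc1ccc([C@H]2Oc3cc(OC)cc([C@@H]4[C@H](c5cc(OC)cc(OC)c5)[C@@H](c5ccc(OC)cc5)O[C@H]4c4ccc(OC)cc4)c3[C@@H]2c2cc(OC)c3c(c2)[C@@H](c2cc(OC)cc(OC)c2)[C@H](c2ccc(OC)cc2)O3)cc1 | intermediate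
41 | target | Oc1ccc([C@H]2Oc3cc(O)cc([C@@H]4[C@H](c5cc(O)cc(O)c5)[C@@H](c5ccc(O)cc5)O[C@H]4c4ccc(O)cc4)c3[C@@H]2c2cc(O)c3c(c2)[C@@H](c2cc(O)cc(O)c2)[C@H](c2ccc(O)cc2)O3)cc1 | target

**Step count and risk**

Total step count: 24. Longest linear sequence: 22 steps (1–6, then 9–24); steps 7 and 8 are the side branch to coumarin 15.

The three steps most likely to fail:

Step 23. The reversible ionisation at C2' and C5' may not settle on the trans,cis,trans arrangement. The p-anisyl cation may also be captured irreversibly by a neighbouring electron-rich ring (Friedel–Crafts closure to an indane) faster than by the hydroxyl group. The fallback replaces thermodynamic cyclodehydration by kinetic C-arylation of a cyclic oxocarbenium ion; it sets out from lactone 37 and comes back at 40. The C5 epimers of 37 are separated, the cis epimer being recycled by brief TFA treatment (the p-anisyl lactone C–O bond ionises and recloses trans), to give the single trans lactone (3R,4S,5R)-4-B-3-(3,5-dimethoxyphenyl)-5-(4-methoxyphenyl)dihydrofuran-2(3H)-one F1. DIBAL-H at −78 °C gives the lactol (3R,4S,5R)-4-B-3-(3,5-dimethoxyphenyl)-5-(4-methoxyphenyl)tetrahydrofuran-2-ol F2, and acetic anhydride with pyridine gives its anomeric acetate F3. BF3·OEt2 and bis(4-methoxyphenyl)zinc (from 35 and ZnCl2) in CH2Cl2 at −78 °C should then deliver the aryl group to the oxocarbenium ion anti to the neighbouring 3,5-dimethoxyphenyl group, as in C-aryl glycoside synthesis, and give 40.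

Step 18. The Z-alkene forces the bulky group B into the axial position of the chair, so a boat pathway or incomplete control of ketene acetal geometry may erode the C3'/C4' relationship. The fallback replaces sigmatropic chirality transfer by a catalyst-controlled intermolecular allylation; it sets out from triflate 24 and comes back at 34. Sonogashira coupling of 24 with prop-2-yn-1-ol gives 3-B-prop-2-yn-1-ol F4, Red-Al reduces it to (E)-3-B-prop-2-en-1-ol F5, and methyl chloroformate with pyridine gives the allylic methyl carbonate F6. Dual catalysis by an iridium phosphoramidite complex and benzotetramisole (stereodivergent allylic substitution of aryl acetic acid esters) joins F6 with pentafluorophenyl (3,5-dimethoxyphenyl)acetate F7 (from 28, pentafluorophenol and EDC) to give the branched ester pentafluorophenyl (2R,3S)-3-B-2-(3,5-dimethoxyphenyl)pent-4-enoate F8, the enantiomers of the two catalysts being chosen for this isomer. LiOH/H2O2 gives the acid (2R,3S)-3-B-2-(3,5-dimethoxyphenyl)pent-4-enoic acid F9, whose vinyl group is cleaved as in step 19 to give 34.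

Step 9. Insertion of the peri-substituted C3=C4 bond into the aryl–rhodium bond may be slow, so that protodeboronation of 12 outruns the addition. The fallback forms the aryl–C4 bond first and creates the stereocentre by delivering hydride instead of the aryl group; it sets out from 12 and 15 and comes back at 16. Oxidative Heck coupling (Pd(OAc)2, 1,10-phenanthroline, O2, DMF, 80 °C) gives the 4-arylcoumarin 4-A-5-(benzyloxy)-7-methoxycoumarin F10. Copper hydride asymmetric conjugate reduction (Cu(OAc)2, DTBM-SEGPHOS of the appropriate hand, diethoxymethylsilane, t-BuOH, toluene), followed by acidic work-up to re-lactonise, gives 16.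

**Further compounds**

F1 | step 23 | (3R,4S,5R)-4-B-3-(3,5-dimethoxyphenyl)-5-(4-methoxyphenyl)dihydrofuran-2(3H)-one | COc1ccc([C@H]2Oc3cc(OC)cc([C@H]4[C@H](c5ccc(OC)cc5)OC(=O)[C@H]4c4cc(OC)cc(OC)c4)c3[C@@H]2c2cc(OC)c3c(c2)[C@@H](c2cc(OC)cc(OC)c2)[C@H](c2ccc(OC)cc2)O3)cc1
F2 | step 23 | (3R,4S,5R)-4-B-3-(3,5-dimethoxyphenyl)-5-(4-methoxyphenyl)tetrahydrofuran-2-ol (anomer mixture) | COc1ccc([C@H]2Oc3cc(OC)cc([C@H]4[C@H](c5ccc(OC)cc5)OC(O)[C@H]4c4cc(OC)cc(OC)c4)c3[C@@H]2c2cc(OC)c3c(c2)[C@@H](c2cc(OC)cc(OC)c2)[C@H](c2ccc(OC)cc2)O3)cc1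
F3 | step 23 | acetate of F2 (anomer mixture) | COc1ccc([C@H]2Oc3cc(OC)cc([C@H]4[C@H](c5ccc(OC)cc5)OC(OC(C)=O)[C@H]4c4cc(OC)cc(OC)c4)c3[C@@H]2c2cc(OC)c3c(c2)[C@@H](c2cc(OC)cc(OC)c2)[C@H](c2ccc(OC)cc2)O3)cc1
F4 | step 18 | 3-B-prop-2-yn-1-ol | COc1ccc([C@H]2Oc3cc(OC)cc(C#CCO)c3[C@@H]2c2cc(OC)c3c(c2)[C@@H](c2cc(OC)cc(OC)c2)[C@H](c2ccc(OC)cc2)O3)cc1
F5 | step 18 | (E)-3-B-prop-2-en-1-ol | COc1ccc([C@H]2Oc3cc(OC)cc(/C=C/CO)c3[C@@H]2c2cc(OC)c3c(c2)[C@@H](c2cc(OC)cc(OC)c2)[C@H](c2ccc(OC)cc2)O3)cc1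
F6 | step 18 | (E)-3-B-prop-2-en-1-yl methyl carbonate | COc1ccc([C@H]2Oc3cc(OC)cc(/C=C/COC(=O)OC)c3[C@@H]2c2cc(OC)c3c(c2)[C@@H](c2cc(OC)cc(OC)c2)[C@H](c2ccc(OC)cc2)O3)cc1
F7 | step 18 | pentafluorophenyl (3,5-dimethoxyphenyl)acetate | COc1cc(CC(=O)Oc2c(F)c(F)c(F)c(F)c2F)cc(OC)c1
F8 | step 18 | pentafluorophenyl (2R,3S)-3-B-2-(3,5-dimethoxyphenyl)pent-4-enoate | COc1ccc([C@H]2Oc3cc(OC)cc([C@@H](C=C)[C@H](c4cc(OC)cc(OC)c4)C(=O)Oc4c(F)c(F)c(F)c(F)c4F)c3[C@@H]2c2cc(OC)c3c(c2)[C@@H](c2cc(OC)cc(OC)c2)[C@H](c2ccc(OC)cc2)O3)cc1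
F9 | step 18 | (2R,3S)-3-B-2-(3,5-dimethoxyphenyl)pent-4-enoic acid | COc1ccc([C@H]2Oc3cc(OC)cc([C@@H](C=C)[C@H](c4cc(OC)cc(OC)c4)C(=O)O)c3[C@@H]2c2cc(OC)c3c(c2)[C@@H](c2cc(OC)cc(OC)c2)[C@H](c2ccc(OC)cc2)O3)cc1
F10 | step 9 | 4-A-5-(benzyloxy)-7-methoxycoumarin | O=c1cc(-c2cc(OC)c3c(c2)[C@@H](c2cc(OC)cc(OC)c2)[C@H](c2ccc(OC)cc2)O3)c2c(OCc3ccccc3)cc(OC)cc2o1
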